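- The leftover L, the share of the starting material charged that is not yet product, stood at 81.9 % after 50.0 min in the oak run and at 47.7 % after 20.0 min in the alder run, and it is L, not the product, that gets reckoned with.

common to all: starting material 0.73 M; reagent 0.694 M
- oak: free catalyst 24 mM; temperature −40 °C; run made earlier
- alder: free catalyst 54 mM; temperature −28 °C; run made earlier
- north-west: free catalyst 36 mM; temperature −20 °C; time 30 min
- south-east: free catalyst 36 mM; temperature −35 °C; time 30 min
- south: free catalyst 36 mM; at −35 °C until 10 min, from then on at −20 °C; time 30 min

- oak (time / min: product / %): 4.00: 0; 8.00: 4.4; 20.0: 7.2; 50.0: 18.1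
- alder (time / min: product / %): 1.33: 5.3; 3.00: 9.1; 8.00: 24.1; 20.0: 52.3

(scatter of a reading: 1 percentage point)

* the flask with the highest amount of product, in percent of the starting material charged ("all alike" if they lie within 1.5 percentage points) (north-west / south-east / south / all alike)
* final product, as a percentage of the starting material charged, in north-west
* final product, as a percentage of the starting material charged, in south-east
* final product, as a percentage of the starting material charged, in south



- Own reckoning: if the rate is k·L, with k a rate constant, then −ln L grows as k·t, so the last readings give k = 0.00399 min⁻¹ for oak and 0.0370 min⁻¹ for alder.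
- Taking k as proportional to the free catalyst charged, the readings put alder at 4.12 times oak per unit of catalyst, which reads as an activation energy Ea of 56.1 kJ mol⁻¹, a reading from two runs that changed catalyst and temperature together.
- In this reckoning north-west starts at k = 0.0588 min⁻¹ and south-east at k = 0.0110 min⁻¹.
- The rate falls with L, so the quantity to carry is the accumulated slowing E = k·t, summed over the stretches of a run, which is 1.77 for north-west.
- By 30 min, this reckoning has the rate in north-west down by a factor 5.87, and in south-east, where E is 0.330, by 1.39.
- South collects 1.29, which lies below the E of north-west.
- Product as 1 − exp(−E) then reads 83.0 % for north-west, 28.1 % for south-east and 72.5 % for south, each below the 95.1 % that the reagent, the limiting reagent, allows.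
- The forecast names north-west and gives 80 % (64 % to 90 %), 28 % (20 % to 37 %) and 70 % (55 % to 82 %), below the own reckoning for north-west and south, and it says: “The catalyst order is assumed, because the two runs changed catalyst and temperature together”.
- The flasks give 80.9 % in north-west, 29.9 % in south-east and 70.5 % in south.

    catalyst intermediate C → by-product + catalyst intermediate D (k = 11.4 min⁻¹, Ea = 68.0 kJ mol⁻¹)
    catalyst intermediate D → free catalyst + product (k = 14.8 min⁻¹, Ea = 55.0 kJ mol⁻¹)
    starting material + free catalyst → catalyst intermediate A (k = 448 M⁻¹ min⁻¹, Ea = 44.0 kJ mol⁻¹)
    catalyst intermediate A → catalyst intermediate B (k = 5.74 min⁻¹, Ea = 68.0 kJ mol⁻¹)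
    reagent + catalyst intermediate B → catalyst intermediate C (k = 2.19 M⁻¹ min⁻¹, Ea = 36.0 kJ mol⁻¹)
    (constants at −20 °C)

- Read back from its product, E in north-west is 1.66 against the carried 1.77. At 9.32 min in north-west, catalyst intermediate B is made 1.02 times as fast as it is used up, and catalyst intermediate A 0.992 times. At 30.0 min in north-west, catalyst intermediate B, the resting state, holds 92.6 % of the catalyst charged. A neighbour of north-west charged with 0.0090 M of free catalyst, a quarter of the charge, is reckoned at an E of 0.441, hence 35.7 % product, and that neighbour gives 32.2 %, under the low end of the forecast for north-west, 64 %.

(The runs come from a simulation for an exercise.)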